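**Plan**

Numbering: ring A is C1 (OH), C2 (Br), C3 (H), C4 (O–aryl), C5 (Br), C6 (Br); ring B is C1' (ether O), C2' (OH), C3' (Br), C4' (Br), C5' (OH), C6' (Br).
Retrosynthesis: the C2' and C5' hydroxyls become methyl ethers and the C2–Br and C6–Br bonds, both ortho to the C1 hydroxyl, are cut first. Ring A is then cut at C4–C5 and C1–C6 into a 2-aryloxyfuran (C1 to C4 plus the oxygen that becomes the C1 hydroxyl) and a 1-bromovinyl sulfoxide (C5 and C6, a bromoacetylene equivalent). Last, the furan–O–aryl bond is cut by nitro displacement and the three ring B bromines go back to 2,5-dimethoxyphenol.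
Enabling feature: ring A is a para-dioxygenated benzene (C1–OH, C4–O–aryl) whose C5 bromine lies beside the ether carbon and meta to the hydroxyl, where phenol-directed bromination cannot reach; a 2-oxyfuran plus a two-carbon dienophile builds exactly this pattern.
Forward order: ring B is brominated, joined to the furan and the furan freed of its carboxyl group; ring A is then closed by cycloaddition, sulfenic acid loss and bridge opening; two ortho brominations and demethylation finish.
Stereochemistry: the target has no stereocentre; positional control comes from the ortho rule of the cycloaddition and from hydroxyl-directed bromination.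

Key step: step 6

Remark: the sulfoxide dienophile is used as the racemate and the cycloadduct as whatever diastereomer mixture forms, because sulfur, C5 and the bridgehead centres all lose their configuration on aromatisation.

**Route**

Step 1
Reactants: 1 2,5-dimethoxyphenol
Product: 2 3,4,6-tribromo-2,5-dimethoxyphenol
Conditions: Br2 (3.5 equiv), AcOH, 20 → 60 °C
Reagents that add atoms: bromine, BrBr
Why: Electrophilic aromatic bromination, in which the hydroxyl group activates C6' and C4' and the C2' methoxy group activates C3', and since these are the only ring hydrogens exhaustive bromination can lead to one tribromide only.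

Step 2
Reactants: 2 3,4,6-tribromo-2,5-dimethoxyphenol; 3 methyl 5-nitrofuran-2-carboxylate
Product: 4 methyl 5-(3,4,6-tribromo-2,5-dimethoxyphenoxy)furan-2-carboxylate
Conditions: K2CO3, DMSO, 25 → 60 °C
Reagents that add atoms: none
Why: Nucleophilic aromatic substitution by addition–elimination, in which the phenoxide adds to furan C5, activated by the nitro group and the conjugated ester, and nitrite leaves, a displacement well known for 5-nitrofuran-2-carboxylates.

Step 3
Reactants: 4 methyl 5-(3,4,6-tribromo-2,5-dimethoxyphenoxy)furan-2-carboxylate
Product: 5 5-(3,4,6-tribromo-2,5-dimethoxyphenoxy)furan-2-carboxylic acid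
Conditions: LiOH·H2O (3 equiv), THF/H2O, 0 °C → rt; then 1 M HCl, 0 °C, to pH 3
Reagents that add atoms: lithium hydroxide (its oxygen becomes the acid OH), [Li+].[OH-]
Why: Ester saponification, in which hydroxide should attack the unhindered methyl ester faster than furan C5, and the carboxylate once formed deactivates the ring against loss of the aryloxy group; aryl bromides and methyl ethers are inert.

Step 4
Reactants: 5 5-(3,4,6-tribromo-2,5-dimethoxyphenoxy)furan-2-carboxylic acid
Product: 6 2-(3,4,6-tribromo-2,5-dimethoxyphenoxy)furan
Conditions: Ag2CO3 (10 mol %), AcOH (5 mol %), DMSO, 120 °C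
Reagents that add atoms: none
Why: Silver-catalysed protodecarboxylation of a heteroaromatic carboxylic acid, in which the silver-bound carboxylate loses CO2 to a 2-furyl–Ag species that is protonated, a process helped by the ring oxygen and the electron-rich aryloxy-substituted furan and one that leaves aryl bromides untouched.

Step 5
Reactants: 7 phenyl vinyl sulfoxide
Product: 9 1-bromovinyl phenyl sulfoxide, via 1,2-dibromoethyl phenyl sulfoxide 8 (not isolated)
Conditions: Br2 (1.05 equiv), CH2Cl2, 0 °C → rt; then Et3N (1.5 equiv), 0 °C → rt
Reagents that add atoms: bromine, BrBr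
Why: Bromine addition across the vinyl group followed by E1cB-type dehydrobromination, in which Et3N removes the acidic proton α to sulfur and bromide leaves from the β-carbon, so the remaining bromine sits on the sulfur-bearing carbon.

Step 6
Reactants: 6 2-(3,4,6-tribromo-2,5-dimethoxyphenoxy)furan; 9 1-bromovinyl phenyl sulfoxide
Product: 12 3-bromo-4-(3,4,6-tribromo-2,5-dimethoxyphenoxy)phenol, via sulfinyl oxanorbornene cycloadduct 10 (not isolated), via bromo oxanorbornadiene 11 (not isolated)
Conditions: 9 (2 equiv), toluene, 80 → 110 °C, sealed tube, argon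
Reagents that add atoms: none
Why: Normal-electron-demand Diels–Alder reaction: the HOMO of the 2-aryloxyfuran, largest at the unsubstituted α-carbon (ring A C1), meets the LUMO of the α-bromovinyl sulfoxide, largest at its CH2 terminus (C6), so that C1–C6 and C4–C5 form in one concerted, asynchronous (4+2) event that closes the six-membered carbocycle of ring A as 7-oxanorbornene 10. At the reaction temperature 10 should lose PhSOH by thermal syn-elimination through a five-membered cyclic transition state that can use either C6 hydrogen, and in oxanorbornadiene 11 the ketal-type C4–O bridge bond ionises to an aryloxy-stabilised cyclohexadienyl cation that sheds the C1 proton, which turns the bridge oxygen into the C1 hydroxyl. The closest known reactions are the cycloadditions of 2-alkoxyfurans with alkynes, whose 1-alkoxy-7-oxanorbornadienes open to 4-alkoxyphenols, and the use of phenyl vinyl sulfoxide as an acetylene equivalent in Diels–Alder reactions. No stereocentre is set, since sulfur, C5 and both bridgeheads lose their configuration on elimination and aromatisation, so endo/exo and facial selectivity do not matter. The step needs regioselectivity (bromine at C5 beside the ether carbon, not beside the hydroxyl carbon), which the ortho rule secures by pairing the donor-bearing furan carbon with the acceptor-bearing dienophile carbon, and it needs loss of PhSOH instead of HBr, which the base-free thermal conditions favour because only the sulfinyl group has a cyclic syn-elimination path. The reversible furan cycloaddition should be drawn forward because elimination and aromatisation are irreversible.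

Step 7
Reactants: 12 3-bromo-4-(3,4,6-tribromo-2,5-dimethoxyphenoxy)phenol
Product: 13 2,3,6-tribromo-4-(3,4,6-tribromo-2,5-dimethoxyphenoxy)phenol
Conditions: Br2 (2.1 equiv), CH2Cl2/AcOH, 0 °C → rt
Reagents that add atoms: bromine, BrBr
Why: Electrophilic aromatic bromination directed by the free hydroxyl, whose two ortho positions C2 and C6 are open while its para position C4 carries the ether, C3 is meta to it and ring B has no hydrogen left, so two equivalents of bromine should stop at the 2,6-dibrominated phenol.

Step 8
Reactants: 13 2,3,6-tribromo-4-(3,4,6-tribromo-2,5-dimethoxyphenoxy)phenol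
Product: 14 2,3,5-tribromo-6-(2,3,5-tribromo-4-hydroxyphenoxy)benzene-1,4-diol (target)
Conditions: BBr3 (6 equiv), CH2Cl2, −78 °C → rt; then degassed H2O, 0 °C
Reagents that add atoms: none
Why: Lewis acid cleavage of aryl methyl ethers, in which BBr3 binds each methoxy oxygen and bromide attacks the methyl carbon (SN2), while the diaryl ether and the aryl bromides are not touched and water then frees the C2' and C5' hydroxyls.

**Compound list**

1 | 2,5-dimethoxyphenol | COc1ccc(OC)c(O)c1 | starting material
2 | 3,4,6-tribromo-2,5-dimethoxyphenol | Oc1c(OC)c(Br)c(Br)c(OC)c1Br | intermediate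
3 | methyl 5-nitrofuran-2-carboxylate | COC(=O)c1ccc(o1)[N+](=O)[O-] | starting material
4 | methyl 5-(3,4,6-tribromo-2,5-dimethoxyphenoxy)furan-2-carboxylate | COC(=O)c1ccc(Oc2c(OC)c(Br)c(Br)c(OC)c2Br)o1 | intermediate
5 | 5-(3,4,6-tribromo-2,5-dimethoxyphenoxy)furan-2-carboxylic acid | OC(=O)c1ccc(Oc2c(OC)c(Br)c(Br)c(OC)c2Br)o1 | intermediate
6 | 2-(3,4,6-tribromo-2,5-dimethoxyphenoxy)furan | c1coc(Oc2c(OC)c(Br)c(Br)c(OC)c2Br)c1 | intermediate
7 | phenyl vinyl sulfoxide (racemic at sulfur) | C=CS(=O)c1ccccc1 | starting material
8 | 1,2-dibromoethyl phenyl sulfoxide (diastereomer mixture; formed and consumed in the flask) | BrCC(Br)S(=O)c1ccccc1 | intermediate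
9 | 1-bromovinyl phenyl sulfoxide (racemic at sulfur) | C=C(Br)S(=O)c1ccccc1 | intermediate
10 | 2-bromo-2-(phenylsulfinyl)-1-(3,4,6-tribromo-2,5-dimethoxyphenoxy)-7-oxabicyclo[2.2.1]hept-5-ene (diastereomer mixture; formed and consumed in the flask) | O=S(c1ccccc1)C1(Br)CC2C=CC1(Oc1c(OC)c(Br)c(Br)c(OC)c1Br)O2 | intermediate
11 | 2-bromo-1-(3,4,6-tribromo-2,5-dimethoxyphenoxy)-7-oxabicyclo[2.2.1]hepta-2,5-diene (racemic; formed and consumed in the flask) | BrC1=CC2C=CC1(Oc1c(OC)c(Br)c(Br)c(OC)c1Br)O2 | intermediate
12 | 3-bromo-4-(3,4,6-tribromo-2,5-dimethoxyphenoxy)phenol | Oc1ccc(Oc2c(OC)c(Br)c(Br)c(OC)c2Br)c(Br)c1 | intermediate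
13 | 2,3,6-tribromo-4-(3,4,6-tribromo-2,5-dimethoxyphenoxy)phenol | Oc1c(Br)cc(Oc2c(OC)c(Br)c(Br)c(OC)c2Br)c(Br)c1Br | intermediate
14 | 2,3,5-tribromo-6-(2,3,5-tribromo-4-hydroxyphenoxy)benzene-1,4-diol | Oc1c(Br)cc(Oc2c(O)c(Br)c(Br)c(O)c2Br)c(Br)c1Br | target

**Step count and risks**

Total step count: 8 (step 5 is a one-flask, two-stage operation).
Longest linear sequence: 7 steps (steps 1, 2, 3, 4, 6, 7, 8); step 5 feeds into step 6.

Steps most likely to fail:

Step 6. The cycloaddition may be too slow or too reversible below the temperature at which the aryloxyfuran degrades. An adduct that ionises at its ketal carbon before the sulfenic acid has left may also expel HBr, which would leave the sulfinyl group on the ring in place of bromine. The fallback abandons the ring construction and sets out from 2. Nucleophilic aromatic substitution on 3-bromo-4-fluorobenzaldehyde (K2CO3, DMF, 100 °C; the fluoride para to the formyl group is displaced) should give 3-bromo-4-(3,4,6-tribromo-2,5-dimethoxyphenoxy)benzaldehyde F1. Baeyer–Villiger oxidation with mCPBA in CH2Cl2 should convert it into 3-bromo-4-(3,4,6-tribromo-2,5-dimethoxyphenoxy)phenyl formate F2, and methanolysis (catalytic K2CO3, MeOH) rejoins the route at 12. The C5 bromine then comes from the building block.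

Step 2. The phenoxide of 2 is flanked by a methoxy group and a bromine and is made less nucleophilic by three bromines, so its addition to the nitrofuran may be slower than base-induced degradation of the ester-bearing nitrofuran. The fallback sets out from 2 and uses 5-nitrofuran-2-carbaldehyde, whose formyl group activates C5 more strongly than an ester does (K2CO3, DMSO, rt), to give 5-(3,4,6-tribromo-2,5-dimethoxyphenoxy)furan-2-carbaldehyde F3. Pinnick oxidation (NaClO2, NaH2PO4, 2-methyl-2-butene, t-BuOH/H2O) then leads to acid 5, where the route continues with step 4.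

Step 1. The third bromination, at C3', is activated by only one ortho methoxy group and is flanked by bromine; it may stall at the dibromide, and forcing it may oxidise the electron-rich phenol. The fallback sets out from 1 and brings in the last bromine through a carbanion. Br2 (2 equiv, CH2Cl2, 0 °C) should give 4,6-dibromo-2,5-dimethoxyphenol F4, and MOMCl with iPr2NEt protects it as 1,3-dibromo-2,5-dimethoxy-4-(methoxymethoxy)benzene F5. LiN(iPr)2 (THF, −78 °C) removes the single remaining ring proton, acidified by the neighbouring methoxy group and bromine (directed ortho-metalation), to give [2,4-dibromo-3,6-dimethoxy-5-(methoxymethoxy)phenyl]lithium F6. BrCCl2CCl2Br brominates this to 1,2,4-tribromo-3,6-dimethoxy-5-(methoxymethoxy)benzene F7; a halogen shift in F6 would be harmless because every ring position ends up brominated. HCl in MeOH removes the acetal and rejoins the route at 2.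

**Further compounds**

F1 | step 6 | 3-bromo-4-(3,4,6-tribromo-2,5-dimethoxyphenoxy)benzaldehyde | O=Cc1ccc(Oc2c(OC)c(Br)c(Br)c(OC)c2Br)c(Br)c1
F2 | step 6 | 3-bromo-4-(3,4,6-tribromo-2,5-dimethoxyphenoxy)phenyl formate | O=COc1ccc(Oc2c(OC)c(Br)c(Br)c(OC)c2Br)c(Br)c1
F3 | step 2 | 5-(3,4,6-tribromo-2,5-dimethoxyphenoxy)furan-2-carbaldehyde | O=Cc1ccc(Oc2c(OC)c(Br)c(Br)c(OC)c2Br)o1
F4 | step 1 | 4,6-dibromo-2,5-dimethoxyphenol | COc1cc(Br)c(OC)c(Br)c1O
F5 | step 1 | 1,3-dibromo-2,5-dimethoxy-4-(methoxymethoxy)benzene | COCOc1c(OC)cc(Br)c(OC)c1Br
F6 | step 1 | [2,4-dibromo-3,6-dimethoxy-5-(methoxymethoxy)phenyl]lithium | [Li]c1c(OC)c(OCOC)c(Br)c(OC)c1Br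
F7 | step 1 | 1,2,4-tribromo-3,6-dimethoxy-5-(methoxymethoxy)benzene | COCOc1c(OC)c(Br)c(Br)c(OC)c1Br
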